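Weigh the amounts first: this flask holds 10 µM of precatalyst against 20 mM of substrate, far less, and precatalyst must meet partner before it works as catalyst.

substrate 20 mM; partner 50.0 mM; precatalyst 10 µM

    substrate + catalyst → catalyst + intermediate (k1 = 16000 /M/min)
    partner + catalyst + intermediate → catalyst + product (k2 = 1.2 × 10⁵ /M²/min)
    partner + precatalyst → catalyst + spent reagent (k3 = 0.39 /M/min)

- the form that holds most of the catalyst when 10% of the substrate are converted (precatalyst / catalyst)
- its share of the catalyst then
- factor on the rate of making product when 10% of the substrate are converted if precatalyst is charged twice over
- factor on the rate when 10% of the substrate are converted if precatalyst is charged at 50 µM instead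

Begin with the bench rule: count the whole charge as working catalyst. With L = ln(1/(1 − conversion)) = 0.105, the rule gives

full-charge time = L / (16000 /M/min × 10 µM) = 0.659 min

and a rate proportional to the charge. Now find its border. Conversion to 10% can consume 4.00% of the partner, so treat activation as pseudo-first-order:

activation time = 1 / (0.39 /M/min × 50.0 mM) = 51.3 min

The rule needs the ratio of activation time to full-charge time well below one, but this flask gives 77.8, so drop the rule. Let catalyst instead rise in a straight line from zero, and integrate the loss of substrate against it:

time to conversion = sqrt(2 × activation time × full-charge time) = 8.22 min

lit share = time to conversion / activation time = 16.0%

The lit share is the part of the charge reckoned, on that straight line, to have become catalyst at that conversion. My reckoning therefore leaves 84.0% as precatalyst. At equal conversion, I take the intermediate as equal, so the rate follows charge times lit share, which grows as the root of the charge: a factor of 1.41 for twice the charge and 2.24 at 50 µM.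

The forecast gives precatalyst at 84.8%, with factors 1.44 and 2.3, reasoning that “the rate scales with active catalyst”. Its numbers are larger than mine.

The simulation gives precatalyst at 84.8%, with factors 1.44 and 2.30. Watch the rate: precatalyst stands outside the working round, and in this flask at 30.6 min, at 70 percent conversion, the rate of making product is 15 times its value at 10% conversion. At 8.44 min catalyst in this flask holds 15.2% of the charge, against a reckoned lit share of 16.0%. Apply the lit share to the flask with twice the precatalyst: it is reckoned to fall to 11.3%, which at equal intermediate puts the rate up by a factor of 1.41, and that flask's run gives 1.44.

All constants are those of an exercise.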